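**Plan** (atom numbers in the text are carotenoid numbers of the target; locants inside compound names are IUPAC locants)

- Cuts: C11=C12 and C11'=C12' (two Horner–Wadsworth–Emmons olefinations on a C10 bis(phosphonate)); C7–C8 (alkylation of a 2-lithiofuran, the furan being the masked C8–C11 keto-enal that carries C19 on its 3-position); the C19 ester C–O; and, in the β ring, C2–C3 and C5–C6.
- Enabling feature: in the β ring the quaternary C1 (gem-dimethyl) lies between C2 and C6(–C7), which is a 3,3-dimethylglutarate unit, and C3(O)–C4–C5(CH3) is a crotonate unit. One Michael–Dieckmann [3+3] annulation of the glutarate enolate onto methyl crotonate therefore closes the carbocycle with C7 already in place.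
- Forward order: β ring (steps 1–6), C7 bromide (7–9), furan alkylation, esterification and furan opening to the C8–C11 keto-enal (10–13); ε-C15 aldehyde from α-ionone (14–17); C10 bis(phosphonate) (18–20); chain joined as ε-C15 + C10 (21), then + β half (22).
- Stereochemistry: C3 from a ketoreductase reduction of enone 8 (the C6 epimers converge when the double bond moves to C5=C6 in step 6); C3' and C6' from a ketoreductase kinetic resolution of racemic ketone 25; C9=C10 from the furan opening and isomerisation; the remaining chain double bonds from E-selective olefinations and the purchased E building blocks.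

Key step: step 2

Assumption: the two ketoreductases (steps 5 and 16) are taken from a commercial screening panel and are defined here by the alcohol configuration they must deliver, with 2-propanol recycling the cofactor; all polyenes are handled under argon in dim light.

**Route**

Step 1
Reactants: 1 3,3-dimethylpentanedioic acid
Product: 2 di-tert-butyl 3,3-dimethylpentanedioate
Conditions: 2-methylpropene (excess), H2SO4 (cat.), CH2Cl2, sealed flask, 20 °C
Reagents that add atoms: 2-methylpropene, CC(C)=C
Why: Acid-catalysed addition of both carboxylic acids to isobutene (tert-butyl ester formation) should be clean on this diacid and gives the ester pair that the key step needs.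

Step 2
Reactants: 2 di-tert-butyl 3,3-dimethylpentanedioate; 3 methyl (2E)-but-2-enoate
Product: 6 di-tert-butyl 2,2,4-trimethyl-6-oxocyclohexane-1,3-dicarboxylate (racemic diastereomer mixture), via lithium enolate of diester 4 (not isolated), via Michael adduct triester 5 (not isolated)
Conditions: LiN(iPr)2 (1.05 equiv), THF/DMPU, −78 °C; then 3, −78 to 20 °C; aq. NH4Cl
Reagents that add atoms: none
Why: The lithium enolate 4 should add 1,4 to methyl crotonate and so join C6 to C5; proton exchange within adduct 5 (present as its enolate) then places the enolate at C2, which attacks the methyl ester carbon C3 and expels methoxide, the β-keto ester enolate of 6 being the thermodynamic sink. The closest known reaction type is the tandem Michael–Dieckmann (Michael–Claisen) annulation of ester enolates with enoates. The cyclohexanone closes by 6-exo-trig attack of the C2 enolate on the ester carbonyl. The three stereocentres formed (C2, C5, C6) are not controlled and need not be, since C2 loses its helper ester in step 3 and C5 and C6 become sp2 in steps 4 and 6. The step needs 1,4- over 1,2-addition and closure onto C3 instead of closure of the first-formed C4 enolate onto a glutarate ester; the low temperature in THF/DMPU should secure the first, and the two tert-butyl esters, which resist acyl substitution while the methyl ester does not, the second.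

Step 3
Reactants: 6 di-tert-butyl 2,2,4-trimethyl-6-oxocyclohexane-1,3-dicarboxylate
Product: 7 tert-butyl 2,2,6-trimethyl-4-oxocyclohexane-1-carboxylate (racemic cis/trans mixture)
Conditions: DMSO/H2O (20:1), 140 °C
Reagents that add atoms: none
Why: Thermal dealkoxycarbonylation of the β-keto tert-butyl ester (through the acylketene, then hydration and loss of CO2) should remove only the helper ester at C2, because the isolated tert-butyl ester at C6 is inert without acid.

Step 4
Reactants: 7 tert-butyl 2,2,6-trimethyl-4-oxocyclohexane-1-carboxylate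
Product: 8 tert-butyl 2,6,6-trimethyl-4-oxocyclohex-2-ene-1-carboxylate (racemic)
Conditions: IBX (2.5 equiv), DMSO/toluene, 75 °C
Reagents that add atoms: none
Why: IBX dehydrogenation of the ketone (enol capture by hypervalent iodine, then elimination) can only give the C4=C5 enone, since C1 on the other side of the carbonyl is quaternary.

Step 5
Reactants: 8 tert-butyl 2,6,6-trimethyl-4-oxocyclohex-2-ene-1-carboxylate
Product: 9 tert-butyl (4S)-4-hydroxy-2,6,6-trimethylcyclohex-2-ene-1-carboxylate (both C1 epimers)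
Conditions: ketoreductase (KRED, giving the 4S alcohol), NADP+ (cat.), 2-propanol, phosphate buffer pH 7.5, 30 °C
Reagents that add atoms: none
Why: Enzymatic carbonyl reduction (hydride from NADPH) should set C3 (4S in the name) by enzyme control on this isophorone-like enone, while the C6 centre, labile in 8 as the vinylogous β-keto ester position and erased in step 6, needs no control.

Step 6
Reactants: 9 tert-butyl (4S)-4-hydroxy-2,6,6-trimethylcyclohex-2-ene-1-carboxylate
Product: 10 tert-butyl (4R)-4-hydroxy-2,6,6-trimethylcyclohex-1-ene-1-carboxylate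
Conditions: KOtBu (0.3 equiv), t-BuOH/THF, 50 °C
Reagents that add atoms: none
Why: A base-mediated 1,3-prototropic shift through the ester dienolate (deconjugated-to-conjugated ester isomerisation) should move the double bond to the tetrasubstituted C5=C6 position and erase C6 without touching C3; the descriptor changes from S to R only because the ring branches change CIP rank.

Step 7
Reactants: 10 tert-butyl (4R)-4-hydroxy-2,6,6-trimethylcyclohex-1-ene-1-carboxylate
Product: 11 tert-butyl (4R)-4-{[tert-butyl(dimethyl)silyl]oxy}-2,6,6-trimethylcyclohex-1-ene-1-carboxylate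
Conditions: TBSCl, imidazole, DMF, 20 °C
Reagents that add atoms: tert-butyldimethylsilyl chloride, CC(C)(C)[Si](C)(C)Cl
Why: Silylation of the secondary alcohol (silyl ether formation) protects it for the hydride, bromination, organolithium and acylation steps.

Step 8
Reactants: 11 tert-butyl (4R)-4-{[tert-butyl(dimethyl)silyl]oxy}-2,6,6-trimethylcyclohex-1-ene-1-carboxylate
Product: 12 [(4R)-4-{[tert-butyl(dimethyl)silyl]oxy}-2,6,6-trimethylcyclohex-1-en-1-yl]methanol
Conditions: iBu2AlH (3 equiv), CH2Cl2, −78 to 0 °C; aq. potassium sodium tartrate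
Reagents that add atoms: none
Why: Hydride reduction of the hindered conjugated ester with iBu2AlH should give the allylic alcohol (C7), the silyl ether being stable to the reagent.

Step 9
Reactants: 12 [(4R)-4-{[tert-butyl(dimethyl)silyl]oxy}-2,6,6-trimethylcyclohex-1-en-1-yl]methanol
Product: 13 {[(1R)-4-(bromomethyl)-3,5,5-trimethylcyclohex-3-en-1-yl]oxy}(tert-butyl)dimethylsilane
Conditions: CBr4, PPh3, CH2Cl2, 0 °C; used at once
Reagents that add atoms: carbon tetrabromide, BrC(Br)(Br)Br
Why: The Appel reaction converts the primary allylic alcohol into the bromide under neutral conditions that spare the silyl ether.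

Step 10
Reactants: 14 furan-3-ylmethanol; 13 {[(1R)-4-(bromomethyl)-3,5,5-trimethylcyclohex-3-en-1-yl]oxy}(tert-butyl)dimethylsilane
Product: 16 (2-{[(4R)-4-{[tert-butyl(dimethyl)silyl]oxy}-2,6,6-trimethylcyclohex-1-en-1-yl]methyl}furan-3-yl)methanol, via 2-lithio-3-(lithiooxymethyl)furan 15 (not isolated)
Conditions: 14 (1.5 equiv), n-BuLi (3.1 equiv), THF, −78 to 0 °C; then 13, −78 to 20 °C; aq. NH4Cl
Reagents that add atoms: none
Why: Hydroxymethyl-directed lithiation of the furan at its 2-position followed by SN2 alkylation of the furyllithium with the primary allylic bromide should form C7–C8, the lithium alkoxide being the less nucleophilic site.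

Step 11
Reactants: 16 (2-{[(4R)-4-{[tert-butyl(dimethyl)silyl]oxy}-2,6,6-trimethylcyclohex-1-en-1-yl]methyl}furan-3-yl)methanol; 17 (2E)-dodec-2-enoic acid
Product: 18 (2-{[(4R)-4-{[tert-butyl(dimethyl)silyl]oxy}-2,6,6-trimethylcyclohex-1-en-1-yl]methyl}furan-3-yl)methyl (2E)-dodec-2-enoate
Conditions: DCC, DMAP (cat.), CH2Cl2, 0 to 20 °C
Reagents that add atoms: none
Why: Steglich esterification acylates the only free hydroxyl, the primary furylmethyl alcohol (C19), and leaves the E-enoate unchanged.

Step 12
Reactants: 18 (2-{[(4R)-4-{[tert-butyl(dimethyl)silyl]oxy}-2,6,6-trimethylcyclohex-1-en-1-yl]methyl}furan-3-yl)methyl (2E)-dodec-2-enoate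
Product: 19 (2-{[(4R)-4-hydroxy-2,6,6-trimethylcyclohex-1-en-1-yl]methyl}furan-3-yl)methyl (2E)-dodec-2-enoate
Conditions: HF·pyridine, pyridine, THF, 0 to 20 °C
Reagents that add atoms: none
Why: Buffered fluoride cleavage of the silyl ether should free the C3 hydroxyl without affecting the furan or the ester.

Step 13
Reactants: 19 (2-{[(4R)-4-hydroxy-2,6,6-trimethylcyclohex-1-en-1-yl]methyl}furan-3-yl)methyl (2E)-dodec-2-enoate
Product: 21 (2E)-2-{[(4R)-4-hydroxy-2,6,6-trimethylcyclohex-1-en-1-yl]acetyl}-4-oxobut-2-en-1-yl (2E)-dodec-2-enoate, via (2Z) keto-enal isomer 20 (not isolated)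
Conditions: NBS (1.05 equiv), NaHCO3, acetone/H2O (10:1), −20 °C; then pyridine, 20 °C
Reagents that add atoms: water, O
Why: Oxidative furan ring opening (bromination at the free 5-position, hydration at the 2-position, loss of HBr) should unmask the C8 ketone and C11 aldehyde as the Z ene-dione, which pyridine isomerises to the more stable E isomer with C8 trans to C11; the electron-rich furan is expected to react before the ring alkene.

Step 14
Reactants: 22 (3E)-4-(2,6,6-trimethylcyclohex-2-en-1-yl)but-3-en-2-one (racemic α-ionone); 23 diethyl (cyanomethyl)phosphonate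
Product: 24 (2E,4E)-3-methyl-5-(2,6,6-trimethylcyclohex-2-en-1-yl)penta-2,4-dienenitrile (racemic)
Conditions: NaH, THF, 0 to 20 °C; chromatography
Reagents that add atoms: none
Why: Horner–Wadsworth–Emmons olefination of the methyl ketone with the cyanomethylphosphonate anion should give the dienenitrile mainly as the 2E isomer, which is separated from the 2Z isomer.

Step 15
Reactants: 24 (2E,4E)-3-methyl-5-(2,6,6-trimethylcyclohex-2-en-1-yl)penta-2,4-dienenitrile
Product: 25 (2E,4E)-3-methyl-5-(2,6,6-trimethyl-4-oxocyclohex-2-en-1-yl)penta-2,4-dienenitrile (racemic)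
Conditions: t-BuOOH (aq.), NaOCl (aq.), K2CO3, MeCN, 0 °C
Reagents that add atoms: tert-butyl hydroperoxide, CC(C)(C)OO
Why: Radical allylic oxidation with t-BuOOH and hypochlorite should oxidise the ring allylic methylene C3' to the enone, the position activated by the trisubstituted ring alkene.

Step 16
Reactants: 25 (2E,4E)-3-methyl-5-(2,6,6-trimethyl-4-oxocyclohex-2-en-1-yl)penta-2,4-dienenitrile
Product: 26 (2E,4E)-5-[(1R,4R)-4-hydroxy-2,6,6-trimethylcyclohex-2-en-1-yl]-3-methylpenta-2,4-dienenitrile
Conditions: ketoreductase (KRED, accepting the 1R ketone and giving the 4R alcohol), NADP+ (cat.), 2-propanol, phosphate buffer pH 7, DMSO co-solvent, 30 °C; stopped when the 1R ketone is consumed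
Reagents that add atoms: none
Why: Enzymatic carbonyl reduction as a kinetic resolution: an enzyme that accepts the 6'R enantiomer of 25 and delivers hydride to one carbonyl face should give the trans (3'R,6'R) alcohol while the 6'S ketone is recovered, so both ε-ring stereocentres come from the enzyme selection.

Step 17
Reactants: 26 (2E,4E)-5-[(1R,4R)-4-hydroxy-2,6,6-trimethylcyclohex-2-en-1-yl]-3-methylpenta-2,4-dienenitrile
Product: 28 (2E,4E)-5-[(1R,4R)-4-hydroxy-2,6,6-trimethylcyclohex-2-en-1-yl]-3-methylpenta-2,4-dienal, via aluminium aldimine 27 (not isolated)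
Conditions: iBu2AlH (2.5 equiv), CH2Cl2, −78 °C; then wet silica gel, 0 °C
Reagents that add atoms: water, O
Why: Partial reduction of the nitrile with iBu2AlH and mild hydrolysis of the aldimine should give the dienal without disturbing the stereocentres, the allylic alcohol or the double-bond geometry.

Step 18
Reactants: 29 (2E,4E,6E)-2,7-dimethylocta-2,4,6-trienedial
Product: 30 (2E,4E,6E)-2,7-dimethylocta-2,4,6-triene-1,8-diol
Conditions: NaBH4, MeOH/THF, 0 °C
Reagents that add atoms: none
Why: 1,2-Reduction of the two conjugated aldehydes with NaBH4 gives the diol and leaves the triene unchanged.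

Step 19
Reactants: 30 (2E,4E,6E)-2,7-dimethylocta-2,4,6-triene-1,8-diol
Product: 31 (2E,4E,6E)-1,8-dibromo-2,7-dimethylocta-2,4,6-triene
Conditions: PBr3, pyridine (cat.), Et2O, −10 °C; carried on crude
Reagents that add atoms: phosphorus tribromide, BrP(Br)Br
Why: PBr3 converts the two primary allylic alcohols into bromides by SN2 displacement of the phosphite esters.

Step 20
Reactants: 31 (2E,4E,6E)-1,8-dibromo-2,7-dimethylocta-2,4,6-triene
Product: 32 tetraethyl [(2E,4E,6E)-2,7-dimethylocta-2,4,6-triene-1,8-diyl]bis(phosphonate)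
Conditions: P(OEt)3, toluene, 100 °C
Reagents that add atoms: triethyl phosphite, CCOP(OCC)OCC
Why: The Michaelis–Arbuzov reaction of the primary allylic dibromide with triethyl phosphite should give the bis(phosphonate) at the two terminal carbons.

Step 21
Reactants: 32 tetraethyl [(2E,4E,6E)-2,7-dimethylocta-2,4,6-triene-1,8-diyl]bis(phosphonate); 28 (2E,4E)-5-[(1R,4R)-4-hydroxy-2,6,6-trimethylcyclohex-2-en-1-yl]-3-methylpenta-2,4-dienal
Product: 33 diethyl [(2E,4E,6E,8E,10E,12E)-13-[(1R,4R)-4-hydroxy-2,6,6-trimethylcyclohex-2-en-1-yl]-2,7,11-trimethyltrideca-2,4,6,8,10,12-hexaen-1-yl]phosphonate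
Conditions: 32 (4 equiv), KOtBu (1.1 equiv), THF, −30 °C; then 28, −30 to 0 °C
Reagents that add atoms: none
Why: Horner–Wadsworth–Emmons olefination of aldehyde 28 with the monoanion of the bis(phosphonate), used in excess to suppress double olefination, should form the E C11'=C12' bond; the free hydroxyl is less acidic than the phosphonate and is tolerated.

Step 22
Reactants: 33 diethyl [(2E,4E,6E,8E,10E,12E)-13-[(1R,4R)-4-hydroxy-2,6,6-trimethylcyclohex-2-en-1-yl]-2,7,11-trimethyltrideca-2,4,6,8,10,12-hexaen-1-yl]phosphonate; 21 (2E)-2-{[(4R)-4-hydroxy-2,6,6-trimethylcyclohex-1-en-1-yl]acetyl}-4-oxobut-2-en-1-yl (2E)-dodec-2-enoate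
Product: 34 (3R,3'R,6'R)-3,3'-dihydroxy-8-oxo-7,8-dihydro-β,ε-caroten-19-yl (2E)-dodec-2-enoate (siphonein, all-E chain)
Conditions: 33 (1.2 equiv), NaN(SiMe3)2 (1.2 equiv), THF, −78 °C; then 21, −78 to −30 °C
Reagents that add atoms: none
Why: Horner–Wadsworth–Emmons olefination of the polyenyl phosphonate anion with the aldehyde of 21, its most electrophilic carbonyl, at low temperature should form the E C11=C12 bond and complete the chromophore before the anion can attack the ketone or the allylic ester.

**Compound list**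

1 | 3,3-dimethylpentanedioic acid | OC(=O)CC(C)(C)CC(=O)O | starting material
2 | di-tert-butyl 3,3-dimethylpentanedioate | CC(C)(C)OC(=O)CC(C)(C)CC(=O)OC(C)(C)C | intermediate
3 | methyl (2E)-but-2-enoate | C/C=C/C(=O)OC | starting material
4 | lithium enolate of diester 2 | [Li]OC(OC(C)(C)C)=CC(C)(C)CC(=O)OC(C)(C)C | intermediate
5 | 1,3-di-tert-butyl 5-methyl 2,2,4-trimethylpentane-1,3,5-tricarboxylate (Michael adduct, present as its lithium enolate) | COC(=O)CC(C)C(C(=O)OC(C)(C)C)C(C)(C)CC(=O)OC(C)(C)C | intermediate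
6 | di-tert-butyl 2,2,4-trimethyl-6-oxocyclohexane-1,3-dicarboxylate (racemic diastereomer mixture) | O=C1CC(C)C(C(=O)OC(C)(C)C)C(C)(C)C1C(=O)OC(C)(C)C | intermediate
7 | tert-butyl 2,2,6-trimethyl-4-oxocyclohexane-1-carboxylate (racemic cis/trans mixture) | CC1CC(=O)CC(C)(C)C1C(=O)OC(C)(C)C | intermediate
8 | tert-butyl 2,6,6-trimethyl-4-oxocyclohex-2-ene-1-carboxylate (racemic) | CC1=CC(=O)CC(C)(C)C1C(=O)OC(C)(C)C | intermediate
9 | tert-butyl (4S)-4-hydroxy-2,6,6-trimethylcyclohex-2-ene-1-carboxylate (both C1 epimers) | CC1=C[C@@H](O)CC(C)(C)C1C(=O)OC(C)(C)C | intermediate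
10 | tert-butyl (4R)-4-hydroxy-2,6,6-trimethylcyclohex-1-ene-1-carboxylate | CC(C)(C)OC(=O)C1=C(C)C[C@@H](O)CC1(C)C | intermediate
11 | tert-butyl (4R)-4-{[tert-butyl(dimethyl)silyl]oxy}-2,6,6-trimethylcyclohex-1-ene-1-carboxylate | CC(C)(C)OC(=O)C1=C(C)C[C@@H](O[Si](C)(C)C(C)(C)C)CC1(C)C | intermediate
12 | [(4R)-4-{[tert-butyl(dimethyl)silyl]oxy}-2,6,6-trimethylcyclohex-1-en-1-yl]methanol | OCC1=C(C)C[C@@H](O[Si](C)(C)C(C)(C)C)CC1(C)C | intermediate
13 | {[(1R)-4-(bromomethyl)-3,5,5-trimethylcyclohex-3-en-1-yl]oxy}(tert-butyl)dimethylsilane | BrCC1=C(C)C[C@@H](O[Si](C)(C)C(C)(C)C)CC1(C)C | intermediate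
14 | furan-3-ylmethanol | OCc1ccoc1 | starting material
15 | 2-lithio-3-(lithiooxymethyl)furan | [Li]OCc1ccoc1[Li] | intermediate
16 | (2-{[(4R)-4-{[tert-butyl(dimethyl)silyl]oxy}-2,6,6-trimethylcyclohex-1-en-1-yl]methyl}furan-3-yl)methanol | OCc1ccoc1CC1=C(C)C[C@@H](O[Si](C)(C)C(C)(C)C)CC1(C)C | intermediate
17 | (2E)-dodec-2-enoic acid | CCCCCCCCC/C=C/C(=O)O | starting material
18 | (2-{[(4R)-4-{[tert-butyl(dimethyl)silyl]oxy}-2,6,6-trimethylcyclohex-1-en-1-yl]methyl}furan-3-yl)methyl (2E)-dodec-2-enoate | CCCCCCCCC/C=C/C(=O)OCc1ccoc1CC1=C(C)C[C@@H](O[Si](C)(C)C(C)(C)C)CC1(C)C | intermediate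
19 | (2-{[(4R)-4-hydroxy-2,6,6-trimethylcyclohex-1-en-1-yl]methyl}furan-3-yl)methyl (2E)-dodec-2-enoate | CCCCCCCCC/C=C/C(=O)OCc1ccoc1CC1=C(C)C[C@@H](O)CC1(C)C | intermediate
20 | (2Z)-2-{[(4R)-4-hydroxy-2,6,6-trimethylcyclohex-1-en-1-yl]acetyl}-4-oxobut-2-en-1-yl (2E)-dodec-2-enoate | CCCCCCCCC/C=C/C(=O)OC/C(=C/C=O)C(=O)CC1=C(C)C[C@@H](O)CC1(C)C | intermediate
21 | (2E)-2-{[(4R)-4-hydroxy-2,6,6-trimethylcyclohex-1-en-1-yl]acetyl}-4-oxobut-2-en-1-yl (2E)-dodec-2-enoate | CCCCCCCCC/C=C/C(=O)OC\C(=C/C=O)C(=O)CC1=C(C)C[C@@H](O)CC1(C)C | intermediate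
22 | (3E)-4-(2,6,6-trimethylcyclohex-2-en-1-yl)but-3-en-2-one (racemic α-ionone) | CC(=O)/C=C/C1C(C)=CCCC1(C)C | starting material
23 | diethyl (cyanomethyl)phosphonate | CCOP(=O)(CC#N)OCC | starting material
24 | (2E,4E)-3-methyl-5-(2,6,6-trimethylcyclohex-2-en-1-yl)penta-2,4-dienenitrile (racemic) | N#C/C=C(C)/C=C/C1C(C)=CCCC1(C)C | intermediate
25 | (2E,4E)-3-methyl-5-(2,6,6-trimethyl-4-oxocyclohex-2-en-1-yl)penta-2,4-dienenitrile (racemic) | N#C/C=C(C)/C=C/C1C(C)=CC(=O)CC1(C)C | intermediate
26 | (2E,4E)-5-[(1R,4R)-4-hydroxy-2,6,6-trimethylcyclohex-2-en-1-yl]-3-methylpenta-2,4-dienenitrile | N#C/C=C(C)/C=C/[C@H]1C(C)=C[C@H](O)CC1(C)C | intermediate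
27 | (2E,4E)-5-[(1R,4R)-4-hydroxy-2,6,6-trimethylcyclohex-2-en-1-yl]-3-methylpenta-2,4-dien-1-imine (as its aluminium derivative) | N=C/C=C(C)/C=C/[C@H]1C(C)=C[C@H](O)CC1(C)C | intermediate
28 | (2E,4E)-5-[(1R,4R)-4-hydroxy-2,6,6-trimethylcyclohex-2-en-1-yl]-3-methylpenta-2,4-dienal | O=C/C=C(C)/C=C/[C@H]1C(C)=C[C@H](O)CC1(C)C | intermediate
29 | (2E,4E,6E)-2,7-dimethylocta-2,4,6-trienedial | O=C/C(C)=C/C=C/C=C(C)/C=O | starting material
30 | (2E,4E,6E)-2,7-dimethylocta-2,4,6-triene-1,8-diol | OC/C(C)=C/C=C/C=C(C)/CO | intermediate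
31 | (2E,4E,6E)-1,8-dibromo-2,7-dimethylocta-2,4,6-triene | BrC/C(C)=C/C=C/C=C(C)/CBr | intermediate
32 | tetraethyl [(2E,4E,6E)-2,7-dimethylocta-2,4,6-triene-1,8-diyl]bis(phosphonate) | CCOP(=O)(OCC)C/C(C)=C/C=C/C=C(C)/CP(=O)(OCC)OCC | intermediate
33 | diethyl [(2E,4E,6E,8E,10E,12E)-13-[(1R,4R)-4-hydroxy-2,6,6-trimethylcyclohex-2-en-1-yl]-2,7,11-trimethyltrideca-2,4,6,8,10,12-hexaen-1-yl]phosphonate | CCOP(=O)(OCC)C/C(C)=C/C=C/C=C(C)/C=C/C=C(C)/C=C/[C@H]1C(C)=C[C@H](O)CC1(C)C | intermediate
34 | (3R,3'R,6'R)-3,3'-dihydroxy-8-oxo-7,8-dihydro-β,ε-caroten-19-yl (2E)-dodec-2-enoate | CCCCCCCCC/C=C/C(=O)OC\C(=C/C=C/C(C)=C/C=C/C=C(C)/C=C/C=C(C)/C=C/[C@H]1C(C)=C[C@H](O)CC1(C)C)C(=O)CC1=C(C)C[C@@H](O)CC1(C)C | target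

**Count and risks**

Total step count: 22. Longest linear sequence: 14 steps (steps 1 to 13, then step 22).

Steps most likely to fail:

1. Step 2. The hindered enolate may add slowly or 1,2 to the crotonate, and the first-formed C4 enolate may close onto a tert-butyl ester instead of the C2 enolate closing onto C3. Fallback, setting out from 2: double deprotonation with LiN(iPr)2 and trapping with Me3SiCl would give the bis(trimethylsilyl) ketene acetal 1,5-di-tert-butoxy-3,3-dimethyl-1,5-bis(trimethylsilyloxy)penta-1,4-diene F1. A fluoride-catalysed Mukaiyama–Michael addition of F1 to 3 (tetrabutylammonium difluorotriphenylsilicate, THF, −78 °C) and aqueous work-up would give triester 5 as an isolated compound. A separate Dieckmann cyclisation under equilibrating conditions (KOtBu, THF) then returns to the route at 6.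

2. Step 22. The base or the carbanion may expel the allylic acyloxy group from the ene-dione (elimination or conjugate attack) instead of olefinating the aldehyde. Fallback, setting out from 16: silylation of the primary alcohol (TBSCl, imidazole) would give the bis-silyl ether tert-butyl{[(1R)-4-{[3-({[tert-butyl(dimethyl)silyl]oxy}methyl)furan-2-yl]methyl}-3,5,5-trimethylcyclohex-3-en-1-yl]oxy}dimethylsilane F2. Furan opening as in step 13 would give the silyloxymethyl keto-enal F3, whose silyl ether is a poor leaving group. Olefination of F3 with the anion of 33 would give 3,19-bis-O-silyl siphonaxanthin F4, and HF·pyridine would free siphonaxanthin F5. Selective acylation of the primary C19 hydroxyl of F5 with 17 (DCC, DMAP, −20 °C, one equivalent) returns to the route at 34.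

3. Step 13. Electrophilic bromine may attack the tetrasubstituted ring alkene in competition with the furan. Fallback, setting out from 19: direct anodic oxidation in methanol (graphite anode, constant potential set at the furan oxidation wave, which lies below that of the alkene) would give the 2,5-dimethoxy-2,5-dihydrofuran F6. Mild aqueous acid hydrolysis of F6 would give the Z keto-enal 20, and pyridine isomerisation returns to the route at 21.

**Further compounds**

F1 | step 2 | 1,5-di-tert-butoxy-3,3-dimethyl-1,5-bis(trimethylsilyloxy)penta-1,4-diene | CC(C)(C)OC(O[Si](C)(C)C)=CC(C)(C)C=C(O[Si](C)(C)C)OC(C)(C)C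
F2 | step 22 | tert-butyl{[(1R)-4-{[3-({[tert-butyl(dimethyl)silyl]oxy}methyl)furan-2-yl]methyl}-3,5,5-trimethylcyclohex-3-en-1-yl]oxy}dimethylsilane | CC(C)(C)[Si](C)(C)OCc1ccoc1CC1=C(C)C[C@@H](O[Si](C)(C)C(C)(C)C)CC1(C)C
F3 | step 22 | (3E)-3-({[tert-butyl(dimethyl)silyl]oxy}methyl)-5-[(4R)-4-{[tert-butyl(dimethyl)silyl]oxy}-2,6,6-trimethylcyclohex-1-en-1-yl]-4-oxopent-2-enal | CC(C)(C)[Si](C)(C)OC\C(=C/C=O)C(=O)CC1=C(C)C[C@@H](O[Si](C)(C)C(C)(C)C)CC1(C)C
F4 | step 22 | (3R,3'R,6'R)-3,19-bis{[tert-butyl(dimethyl)silyl]oxy}-3'-hydroxy-7,8-dihydro-β,ε-caroten-8-one | CC(C)(C)[Si](C)(C)OC\C(=C/C=C/C(C)=C/C=C/C=C(C)/C=C/C=C(C)/C=C/[C@H]1C(C)=C[C@H](O)CC1(C)C)C(=O)CC1=C(C)C[C@@H](O[Si](C)(C)C(C)(C)C)CC1(C)C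
F5 | step 22 | (3R,3'R,6'R)-3,19,3'-trihydroxy-7,8-dihydro-β,ε-caroten-8-one (siphonaxanthin) | OC\C(=C/C=C/C(C)=C/C=C/C=C(C)/C=C/C=C(C)/C=C/[C@H]1C(C)=C[C@H](O)CC1(C)C)C(=O)CC1=C(C)C[C@@H](O)CC1(C)C
F6 | step 13 | (2-{[(4R)-4-hydroxy-2,6,6-trimethylcyclohex-1-en-1-yl]methyl}-2,5-dimethoxy-2,5-dihydrofuran-3-yl)methyl (2E)-dodec-2-enoate (diastereomer mixture at the acetal carbons) | CCCCCCCCC/C=C/C(=O)OCC1=CC(OC)OC1(OC)CC2=C(C)C[C@@H](O)CC2(C)C
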